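The top of D in the autumn flask cannot be read off its readings, since they step from 2.00 min to 5.00 min with nothing between, and the top may stand in that gap.

- autumn: E 10 mM; Z 40 mM; the very flask that is asked about, followed so far
- flask: E 10 mM; Z 40.0 mM; time 80 min

autumn run (percent of the E charged)

| time / min | D / % | L / % |
|---|---|---|
| 0.833 | 28.1 | 0.6 |
| 2.00 | 55.2 | 1.5 |
| 5.00 | 53.0 | 6.0 |
| 12.0 | 19.8 | 11.2 |
| 30.0 | 1.3 | 11.9 |

(each reading ± 1 percentage point)

- time, not beyond 80 min, at which the flask holds most D
- the amount of D, in percent of the E charged, at that time
- earliest time at which at least nineteen twentieths of that best amount are there, in min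
- latest time at which they still are, in min

- the earlier runs were read with a standard deviation of 1 percentage point
- steps that have been proposed: E + Z -> J + Q; Z + J -> D + Q; Z + D -> L + Q; L -> G; D -> X

Ann and Ben, two chemists, agree on one thing: late in the autumn flask, D, taken as a fraction of the E charged, looks like a straight line in its logarithm, as a pseudo-first-order fall would. So they work in powers of ten. From 19.8 % at 12.0 min to 1.3 % at 30.0 min, D loses 1.18 powers of ten. This gives the decade time, the time in which unfed D drops by one power of ten: 15.2 min. It is a reading, and the last D carries a scatter of 1 percentage point.

Ann holds that the feed of D is over by the highest reading, so the best is 55.2 % at 2.00 min. She points out that the next reading lies 2.2 points lower, which suits a slow decline under that scatter.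

Ben holds that D is still being fed at that time, and he tests her view with the decade time. Between those two readings lie 0.197 decade times, so unfed D should have come down to 35.1 %. Yet it reads 53.0 %, which is higher by 18 points. So D was still being made after the earlier reading, and Ben puts the top inside the gap, above both readings.

His test gives no height. For that he takes the forecast, which starts from the remark “The D tail is clean”: 60 % at 3.1 min, with the span asked for running from 2.2 min to 4.2 min.

The flask gives 60.2 % at 2.99 min, with the span asked for running from 2.16 min to 4.08 min, so the top stands inside the gap as Ben held, later than Ann's reading and earlier than the next one.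

    E + Z → J + Q (k = 0.490 M⁻¹ s⁻¹)
    Z + J → D + Q (k = 0.860 M⁻¹ s⁻¹)
    Z + D → L + Q (k = 0.0170 M⁻¹ s⁻¹)
    L → G (k = 1.20 × 10⁻⁵ s⁻¹)
    D → X (k = 0.00260 s⁻¹)

Ann's view has its region later: at 8.00 min the flask holds E 0.424 % and J 0.552 %, hardly any of the charge left on its way to D. In the neighbour flask with 17 mM of E, the best is 52.4 %. Its span of 80 min holds 5.26 decade times of the autumn reading, and at its end that neighbour flask holds D 0 %.

The readings were generated by integration from invented constants, noise included.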